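**Target check:** the SMILES decodes to (2S)-7,4'-dihydroxy-8,3',5'-tris(3-methylbut-2-enyl)flavanone, C30H36O4. It has one stereocentre, C2, with CIP order O1 > C1' > C3 > H, which gives S.

**Ligand:** whichever DTBM-SEGPHOS antipode gives (2S) is taken in step 11. The sense of induction must be determined by ECD and chiral HPLC. Both antipodes are equally available.

## Retrosynthetic overview

1. Sophoranone comes from its 7-O-TIPS/4'-O-TBS ether by buffered fluoride, so no base touches the molecule after C2 is set.
2. Rings A and B are bought as arenes. Ring C is the only ring formed, and it is formed last by a new enantioselective Rh-catalysed 6-endo hydroacylation of an O-(1-arylvinyl)salicylaldehyde, which makes C3–C4 and sets C2–H.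
3. The formyl group (C4) comes from ArBr by Br/Li exchange and DMF. The 1-arylvinyl ether (C3) comes from an aryl benzoate by titanium methylenation.
4. The ester (O1–C2 bond) comes from A-ring 6-bromo-2-prenyl-3-silyloxyphenol and B-ring 4-silyloxy-3,5-diprenylbenzoic acid.
5. The A ring comes from 4-bromoresorcinol, where Br blocks one ortho site so the Claisen puts prenyl on C8 and later becomes C4. The B ring comes from 4-iodophenol by o,o'-diprenylation and I → CO2H.

## Route

**Step 1**
Reactants: 1, 4-bromoresorcinol
Product: 2, 2-bromo-5-(triisopropylsilyloxy)phenol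
Conditions: TIPSCl (1.0 equiv), imidazole, CH2Cl2/DMF, 0 °C → rt
Reagents that add atoms: TIPSCl, CC(C)[Si](Cl)(C(C)C)C(C)C
Why: Chemoselective phenol silylation, because the OH ortho to Br is hindered and H-bonded to Br, so the bulky silyl chloride takes the OH para to Br.

**Step 2**
Reactants: 2; 3, 3-chloro-3-methylbut-1-yne
Product: 4, [4-bromo-3-(2-methylbut-3-yn-2-yloxy)phenoxy]triisopropylsilane
Conditions: CuCl2·2H2O (1 mol %), DBU, dry MeCN, 0 °C
Reagents that add atoms: 3-chloro-3-methylbut-1-yne (3), C#CC(C)(C)Cl
Why: Cu-catalysed propargylic etherification of a phenol with a tertiary propargyl chloride is mild enough to leave ArBr and ArOTIPS untouched.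

**Step 3**
Reactants: 4
Product: 5, [4-bromo-3-(2-methylbut-3-en-2-yloxy)phenoxy]triisopropylsilane
Conditions: H2 (1 atm), Lindlar catalyst, quinoline, EtOAc, rt
Reagents that add atoms: none
Why: Lindlar semihydrogenation stops at the terminal alkene and does not hydrogenolyse the aryl bromide.

**Step 4**
Reactants: 5
Product: 6, 6-bromo-2-(3-methylbut-2-enyl)-3-(triisopropylsilyloxy)phenol
Conditions: PhNEt2, 130–140 °C
Reagents that add atoms: none
Why: In this aromatic Claisen [3,3] rearrangement, Br blocks one ortho carbon, so allyl inversion delivers a linear prenyl group to the only free ortho carbon (future C8), followed by tautomerisation.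

**Step 5**
Reactants: 7, 4-iodophenol; 8, prenyl bromide
Product: 9, 4-iodo-2,6-bis(3-methylbut-2-enyl)phenol
Conditions: 8 (2.4 equiv, slow addition), KOH (2.5 equiv), H2O, 20–25 °C, vigorous stirring; chromatography (moderate yield, mono-prenyl phenol recycled)
Reagents that add atoms: prenyl bromide (8), CC(C)=CCBr (two equivalents incorporated)
Why: This is phenoxide ortho-C-alkylation in water, where H-bond solvation of the phenoxide oxygen suppresses O-alkylation and iodine blocks the para carbon, so both ortho carbons are prenylated by SN2.

**Step 6**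
Reactants: 9
Product: 10, tert-butyl[4-iodo-2,6-bis(3-methylbut-2-enyl)phenoxy]dimethylsilane
Conditions: TBSOTf, 2,6-lutidine, CH2Cl2, 0 °C
Reagents that add atoms: TBSOTf, CC(C)(C)[Si](C)(C)OS(=O)(=O)C(F)(F)F
Why: The silyl triflate silylates the 2,6-dialkylphenol quickly, and excess lutidine keeps the medium non-acidic for the prenyl groups.

**Step 7**
Reactants: 10
Product: 11, 4-(tert-butyldimethylsilyloxy)-3,5-bis(3-methylbut-2-enyl)benzoic acid
Conditions: i-PrMgCl·LiCl, THF, 0 °C → rt; CO2 (g); 10% citric acid
Reagents that add atoms: carbon dioxide, O=C=O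
Why: I/Mg exchange followed by carboxylation installs the future C2 carbon without touching the silyl ether or the allylic and benzylic C–H bonds.

**Step 8**
Reactants: 6; 11
Product: 12, 6-bromo-2-prenyl-3-(TIPSO)phenyl 4-(TBSO)-3,5-diprenylbenzoate
Conditions: EDC·HCl, DMAP, CH2Cl2, rt
Reagents that add atoms: none (both partners are numbered reactants; water is lost)
Why: Steglich esterification through the acylpyridinium acylates the di-ortho-substituted phenol under HCl-free conditions and forms the O1–C2 bond.

**Step 9**
Reactants: 12
Product: 13, 1-aryloxy-1-arylethene: {4-bromo-3-({1-[4-(TBSO)-3,5-diprenylphenyl]ethenyl}oxy)-2-prenylphenoxy}triisopropylsilane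
Conditions: Cp2TiMe2 (2.5 equiv), toluene, 75 °C, dark; basic alumina
Reagents that add atoms: dimethyltitanocene (delivers CH2), [CH3-].[CH3-].[Ti+4].c1cc[cH-]c1.c1cc[cH-]c1
Why: In the Petasis methylenation, Cp2Ti=CH2 adds [2+2] to the ester C=O and cycloreverts to the enol ether, a standard conversion of aryl benzoates that tolerates ArBr, silyl ethers and trisubstituted alkenes.

**Step 10**
Reactants: 13
Product: 14, 2-({1-[4-(TBSO)-3,5-diprenylphenyl]ethenyl}oxy)-3-prenyl-4-(TIPSO)benzaldehyde
Conditions: n-BuLi (1.1 equiv), THF, −78 °C, 15 min; DMF (3 equiv), −78 → −20 °C; pH 7 phosphate buffer; Et3N-deactivated SiO2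
Reagents that add atoms: DMF, CN(C)C=O
Why: Br/Li exchange at −78 °C is faster than any addition or deprotonation, and formylation with DMF followed by a neutral quench spares the acid-labile enol ether.

**Step 11 (key step)**
Reactants: 14
Product: 15, (2S)-7-(triisopropylsilyloxy)-4'-(tert-butyldimethylsilyloxy)-8,3',5'-triprenylflavanone
Conditions: [Rh(cod)Cl]2 (2.5 mol %), DTBM-SEGPHOS (5.5 mol %, the antipode that gives 2S), NaBArF4 (6 mol %), 2,6-di-tert-butyl-4-methylpyridine (10 mol %), 4 Å MS, 1,4-dioxane, 60 °C
Reagents that add atoms: none (isomerisation)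
Why: Proposed new method: enantioselective Rh(I)-catalysed 6-endo intramolecular hydroacylation of an aryl 1-arylvinyl ether (an O-(α-styrenyl)salicylaldehyde), a substrate class to my knowledge not yet shown in hydroacylation; the cationic Rh-bisphosphine inserts into the formyl C–H with the tethered enol-ether C=C bound, the hydride migrates to the aryl- and oxygen-bearing carbon while Rh takes the unsubstituted CH2 (the reverse insertion gives a crowded tertiary Rh-alkyl that would have to build a quaternary centre and is expected to be reversible and unproductive, as with other 1,1-disubstituted alkenes), this face-selective insertion inside the chiral pocket creates C2–H, and acyl–CH2 reductive elimination from the seven-membered rhodacycle closes ring C irreversibly under base-free conditions so the flavanone cannot racemise by retro-oxa-Michael; the β-aryloxy group is endocyclic and poorly aligned for syn β-O elimination, the hindered pyridine and sieves suppress acid-triggered enol-ether hydrolysis or Prins-type closure, and the trisubstituted prenyl alkenes are too hindered to compete for Rh; the closest known reaction type is Rh/bisphosphine enantioselective hydroacylation of 2-(2-substituted allyl)benzaldehydes and α-substituted 2-vinylbenzaldehydes to 3-substituted tetralones and indanones, the all-carbon-tether analogues.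

**Step 12**
Reactants: 15
Product: 16, (2S)-sophoranone
Conditions: TBAF (3 equiv)/AcOH (3.3 equiv), THF, 0 °C → rt
Reagents that add atoms: none
Why: Buffered fluoride cleaves both aryl silyl ethers without generating free phenoxide (so no ring-opening racemisation at C2) and without strong acid (so no chroman formation from the o-prenylphenols).

## Compound list

| No. | Name | SMILES | Role |
|---|---|---|---|
| 1 | 4-bromoresorcinol | Oc1ccc(Br)c(O)c1 | starting material |
| 2 | 2-bromo-5-(triisopropylsilyloxy)phenol | Oc1cc(O[Si](C(C)C)(C(C)C)C(C)C)ccc1Br | intermediate |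
| 3 | 3-chloro-3-methylbut-1-yne | C#CC(C)(C)Cl | starting material |
| 4 | aryl 1,1-dimethylpropargyl ether | C#CC(C)(C)Oc1cc(O[Si](C(C)C)(C(C)C)C(C)C)ccc1Br | intermediate |
| 5 | aryl 1,1-dimethylallyl ether | C=CC(C)(C)Oc1cc(O[Si](C(C)C)(C(C)C)C(C)C)ccc1Br | intermediate |
| 6 | 6-bromo-2-prenyl-3-(TIPSO)phenol | Oc1c(Br)ccc(O[Si](C(C)C)(C(C)C)C(C)C)c1CC=C(C)C | intermediate |
| 7 | 4-iodophenol | Oc1ccc(I)cc1 | starting material |
| 8 | prenyl bromide | CC(C)=CCBr | starting material |
| 9 | 4-iodo-2,6-diprenylphenol | Oc1c(CC=C(C)C)cc(I)cc1CC=C(C)C | intermediate |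
| 10 | TBS ether of 9 | CC(C)=CCc1cc(I)cc(CC=C(C)C)c1O[Si](C)(C)C(C)(C)C | intermediate |
| 11 | 4-(TBSO)-3,5-diprenylbenzoic acid | OC(=O)c1cc(CC=C(C)C)c(O[Si](C)(C)C(C)(C)C)c(CC=C(C)C)c1 | intermediate |
| 12 | aryl benzoate | O=C(Oc1c(Br)ccc(O[Si](C(C)C)(C(C)C)C(C)C)c1CC=C(C)C)c1cc(CC=C(C)C)c(O[Si](C)(C)C(C)(C)C)c(CC=C(C)C)c1 | intermediate |
| 13 | bromoaryl 1-arylvinyl ether | C=C(Oc1c(Br)ccc(O[Si](C(C)C)(C(C)C)C(C)C)c1CC=C(C)C)c1cc(CC=C(C)C)c(O[Si](C)(C)C(C)(C)C)c(CC=C(C)C)c1 | intermediate |
| 14 | O-(1-arylvinyl)salicylaldehyde | C=C(Oc1c(C=O)ccc(O[Si](C(C)C)(C(C)C)C(C)C)c1CC=C(C)C)c1cc(CC=C(C)C)c(O[Si](C)(C)C(C)(C)C)c(CC=C(C)C)c1 | intermediate |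
| 15 | (2S)-7-O-TIPS-4'-O-TBS-sophoranone | CC(C)=CCc1cc([C@@H]2CC(=O)c3ccc(O[Si](C(C)C)(C(C)C)C(C)C)c(CC=C(C)C)c3O2)cc(CC=C(C)C)c1O[Si](C)(C)C(C)(C)C | intermediate |
| 16 | (2S)-sophoranone | CC(C)=CCc1cc([C@@H]2CC(=O)c3ccc(O)c(CC=C(C)C)c3O2)cc(CC=C(C)C)c1O | target |

## Step count and risks

- **Total steps:** 12.
- **Longest linear sequence:** 9 (steps 1–4, then 8–12). The B-ring branch (steps 5–7) joins at step 8.

**Steps most likely to fail:**

1. **Step 11 (the proposed new step).**
   - Possible failure modes are 5-exo closure to the 2-aryl-2-methylbenzofuran-3(2H)-one, β-aryloxide elimination, decarbonylation, acid-triggered closure of 14 to flavene or flavylium products, or low ee.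
   - Fallback (known chemistry, different disconnection): form C2–C1' instead of C3–C4.
   - Convert iodide 10 into the arylboronic acid (i-PrMgCl·LiCl, then B(OMe)3).
   - Make 7-(TIPSO)-8-prenylchromone from 2,4-dihydroxyacetophenone by the same tert-prenyl ether/Claisen sequence, then 4-O-TIPS, DMF-DMA enaminone formation and cyclisation.
   - Join the two by the established asymmetric 1,4-addition of arylboronic acids to chromones (Pd(II)/t-BuPyOX or Rh(I)/chiral bisphosphine). This gives 15 directly, and step 12 is unchanged.

2. **Step 10.**
   - Possible failure modes are organolithium addition to the styrenyl enol ether and loss of the enol ether or of aldehyde 14 on work-up.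
   - Fallback: carry the C4 carbon from the start so that no organolithium meets the enol ether.
   - Take 2,4-dihydroxybenzaldehyde through 4-O-(1,1-dimethylpropargyl)ation, Lindlar reduction and Claisen rearrangement (directed to C3 by the chelated 2-OH).
   - Then carry out 4-O-TIPS protection, NaBH4 reduction and primary O-TES protection.
   - Esterify with 11, apply Petasis methylenation, remove TES with pyridine-buffered HF·pyridine, and oxidise with MnO2 to reach 14.

3. **Step 5.**
   - The double C-prenylation gives mixtures of O-alkyl, mono-alkyl and chroman products, and the yield is only moderate.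
   - Fallback: replace phenoxide alkylation by cross-coupling.
   - Take 4-hydroxy-3,5-diiodobenzaldehyde to its TBS ether, run a double Stille coupling with tributyl(3-methylbut-2-enyl)stannane (Pd(0), DMF), and oxidise by Pinnick conditions with a large excess of 2-methyl-2-butene. This gives acid 11.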